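Retrosynthesis: the two aryl benzyl ethers and the silyl ether come off last, and the C3 CH2OH group is traced back to a vinyl group (C=C cleavage, reduction).
The oxolane (O1, C2, C3, C4, C5) is then cut at O1–C2 and C2–C3. C2 is bonded only to O1, an aryl group and C3, and C3 bears a single-carbon substituent, so C2 can enter as an aryl carbene on the ring oxygen of a 3,6-dihydro-2H-pyran, whose allylic O–CH2–CH=CH unit becomes the C3 vinyl group after a [2,3] shift of the oxonium ylide.
The cis-2-aryl-3-(silyloxymethyl)dihydropyran is cut at its C=C bond (ring-closing metathesis) and at the O–allyl bond. The resulting syn 2-vinyl-1,3-diol is cut at the carbinol C–C bond into O-benzylvanillin and (Z)-1,4-diborylbut-2-ene, made from butadiene.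
Forward: acyclic syn diad, then the six-membered ring by metathesis, then the five-membered ring by ring contraction, then vinyl to CH2OH and deprotection.
Stereochemistry: C5 from the chiral phosphoric acid in the allylboration, C4 from the (Z) geometry of the boronate through a chair transition state, C2 and C3 from the bridged transition state of the [2,3] shift under control of the cis C4/C5 pair.

Key step: step 7

Remark: 4-benzyloxy-3-methoxybenzaldehyde (4) is taken as a purchasable compound; it is otherwise one O-benzylation away from vanillin.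
Remark: the (S) acid in step 2 is chosen on the assumption that the γ-substituted allyl boronate 3 follows the facial preference of the parent allyl and crotyl pinacol boronates, for which the (R) acid gives Re-face addition to aryl aldehydes.

Step 1
Reactants: 1 buta-1,3-diene; 2 bis(pinacolato)diboron
Product: 3 (Z)-1,4-bis(4,4,5,5-tetramethyl-1,3,2-dioxaborolan-2-yl)but-2-ene
Conditions: Pt(PPh3)4 (3 mol%), toluene, 80 °C, sealed vessel
Reagents that add atoms: none
Why: Platinum-catalysed 1,4-diboration of a conjugated diene, in which insertion of the s-cis diene into the B–Pt–B unit gives a cyclic allyl platinum species whose reductive elimination can only deliver the (Z)-alkene; no stereocentre is formed.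

Step 2
Reactants: 4 4-benzyloxy-3-methoxybenzaldehyde; 3 (Z)-1,4-bis(pinacolboryl)but-2-ene
Product: 6 (1S,2S)-1-(4-benzyloxy-3-methoxyphenyl)-2-ethenylpropane-1,3-diol, via boronate adduct 5 (not isolated)
Conditions: (S)-TRIP [(S)-3,3′-bis(2,4,6-triisopropylphenyl)-1,1′-binaphthyl-2,2′-diyl hydrogen phosphate] (5 mol%), 4 Å molecular sieves, toluene, −40 °C; then NaOH, H2O2, THF–H2O, 0 °C to rt
Reagents that add atoms: hydrogen peroxide, OO
Why: Chiral phosphoric acid-catalysed aldehyde allylboration followed by alkaline peroxide oxidation of the C–B bond: in the closed chair transition state the aryl group is equatorial and the (Z)-CH2Bpin group axial, which makes the product syn (C2), while the (S) acid, hydrogen-bonded to a boronate oxygen and to the formyl hydrogen, is expected to expose the Si face of the aldehyde and so set the (S) carbinol centre (C1); the oxidation replaces boron by hydroxyl without touching either centre.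

Step 3
Reactants: 6 (1S,2S)-1-(4-benzyloxy-3-methoxyphenyl)-2-ethenylpropane-1,3-diol
Product: 7 (1S,2S)-1-(4-benzyloxy-3-methoxyphenyl)-2-{[(triisopropylsilyl)oxy]methyl}but-3-en-1-ol
Conditions: TIPSCl (1.05 equiv), imidazole, DMF, 0 °C
Reagents that add atoms: triisopropylsilyl chloride, CC(C)[Si](Cl)(C(C)C)C(C)C
Why: Imidazole-promoted silylation of an alcohol, which with the bulky triisopropylsilyl chloride at low temperature is selective for the primary hydroxyl over the hindered secondary benzylic one; no stereocentre is involved.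

Step 4
Reactants: 7 (1S,2S)-1-(4-benzyloxy-3-methoxyphenyl)-2-{[(triisopropylsilyl)oxy]methyl}but-3-en-1-ol; 8 allyl bromide
Product: 9 (1S,2S)-1-(allyloxy)-1-(4-benzyloxy-3-methoxyphenyl)-2-{[(triisopropylsilyl)oxy]methyl}but-3-ene
Conditions: NaH, Bu4NI (cat.), THF, 0 °C to rt
Reagents that add atoms: none
Why: Williamson etherification of the secondary hydroxyl group with a reactive allylic bromide; the benzylic C–O bond is not broken, so C1 keeps its configuration, and the bulky triisopropylsilyl group is slow to migrate between the 1,3-related oxygens.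

Step 5
Reactants: 9 (1S,2S)-1-(allyloxy)-1-(4-benzyloxy-3-methoxyphenyl)-2-{[(triisopropylsilyl)oxy]methyl}but-3-ene
Product: 10 (2S,3S)-2-(4-benzyloxy-3-methoxyphenyl)-3-{[(triisopropylsilyl)oxy]methyl}-3,6-dihydro-2H-pyran
Conditions: second-generation Grubbs catalyst (H2IMes)(PCy3)Cl2Ru=CHPh (3 mol%), CH2Cl2 (0.01 M), 40 °C
Reagents that add atoms: none
Why: Ring-closing olefin metathesis of the allyl ether and the vinyl group with loss of ethene closes the unstrained 3,6-dihydro-2H-pyran; no bond to a stereocentre is broken, so the syn diad becomes the 2,3-cis ring.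

Step 6
Reactants: 4 4-benzyloxy-3-methoxybenzaldehyde; 11 p-toluenesulfonyl hydrazide
Product: 13 sodium salt of (E)-N′-(4-benzyloxy-3-methoxybenzylidene)-4-methylbenzenesulfonohydrazide, via tosylhydrazone 12 (not isolated)
Conditions: MeOH, rt; then NaOMe (1.0 equiv), MeOH, rt; evaporation, drying in vacuo
Reagents that add atoms: sodium methoxide, [Na+].[O-]C
Why: Condensation of an aryl aldehyde with a sulfonyl hydrazide (hydrazone formation) followed by deprotonation of the acidic sulfonamide N–H with one equivalent of methoxide gives the dry salt needed for a Bamford–Stevens release of the diazo compound; no stereocentre is involved.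

Step 7
Reactants: 10 (2S,3S)-2-(4-benzyloxy-3-methoxyphenyl)-3-{[(triisopropylsilyl)oxy]methyl}-3,6-dihydro-2H-pyran; 13 sodium salt of the tosylhydrazone of 4
Product: 16 (2S,3R,4S,5S)-2,5-bis(4-benzyloxy-3-methoxyphenyl)-3-ethenyl-4-{[(triisopropylsilyl)oxy]methyl}oxolane, via aryldiazomethane 14 (not isolated), via oxonium ylide 15 (not isolated)
Conditions: 13 (3 equiv, added in portions over several hours), Rh2(OAc)4 (2 mol%), BnEt3NCl (10 mol%), 1,4-dioxane, 40 °C
Reagents that add atoms: none
Why: Proposed new method: on warming with the phase-transfer salt, 13 loses sulfinate (Bamford–Stevens) to release the diazo compound 14 slowly, Rh2(OAc)4 converts it into an electrophilic aryl carbene, and a lone pair of the ring oxygen of 10 adds to the carbene carbon to give the allylic oxonium ylide 15, whose [2,3]-sigmatropic shift joins the ylide carbon to C4 of the dihydropyran, breaks the O1–C6 bond and leaves C5=C6 as the vinyl group. The closest known reactions are the [2,3] rearrangement of carbene-derived allyl oxonium ylides (Doyle–Kirmse type) and the six-to-five ring contraction of cyclic allyl sulfonium ylides; the combination of a donor aryl carbene, intermolecular capture by an ether oxygen and an endocyclic allyl unit is without direct precedent. The oxolane closes by ring contraction: the exocyclic ylide carbon bridges O1 and C4 suprafacially in a five-centre, bicyclo[2.2.1]-like transition state (a 5-exo attack on the ring alkene with the allylic oxygen as leaving group). C3 of the oxolane is set by the ring face that carries the bridge, which should be the face of the cis aryl and CH2OTIPS groups because both then stand exo, clear of the allyl bridge, and this places the new vinyl group trans to CH2OTIPS; C2 is set by the orientation of the ylide aryl group, which should turn away from these exo groups toward the allyl bridge and thus end cis to the vinyl group and trans to the C5 aryl group. Pyramidal inversion at the oxonium oxygen is fast, so the outcome should depend on these transition-state energies and not on which lone pair first binds the carbene. The step needs the concerted [2,3] shift to outrun the Stevens [1,2] shift of the benzylic carbon, cyclopropanation of the ring alkene and coupling of the carbene with 14, for which the aligned allylic O–CH2 bond, the hindered and inductively deactivated cis-disubstituted alkene, the weakly basic aryl and silyl ether oxygens and the slow release of 14 are relied on.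

Step 8
Reactants: 16 (2S,3R,4S,5S)-2,5-bis(4-benzyloxy-3-methoxyphenyl)-3-ethenyl-4-{[(triisopropylsilyl)oxy]methyl}oxolane
Product: 18 [(2S,3S,4S,5S)-2,5-bis(4-benzyloxy-3-methoxyphenyl)-4-{[(triisopropylsilyl)oxy]methyl}oxolan-3-yl]methanol, via ozonide 17 (not isolated)
Conditions: O3, CH2Cl2, −78 °C (Sudan Red 7B end-point); then NaBH4, MeOH, −78 to 0 °C
Reagents that add atoms: ozone, [O-][O+]=O
Why: Ozonolysis of a terminal alkene with reductive borohydride work-up: the monosubstituted vinyl group should react with ozone far faster than the alkoxy arenes or the benzyl ethers when the end-point is shown by a dye, and the cold hydride reduces ozonide 17 directly to the alcohol, so that C3, which would be epimerisable as an aldehyde, keeps its configuration.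

Step 9
Reactants: 18 [(2S,3S,4S,5S)-2,5-bis(4-benzyloxy-3-methoxyphenyl)-4-{[(triisopropylsilyl)oxy]methyl}oxolan-3-yl]methanol
Product: 19 [(2S,3S,4S,5S)-2,5-bis(4-benzyloxy-3-methoxyphenyl)oxolane-3,4-diyl]dimethanol
Conditions: Bu4NF, THF, 0 °C to rt
Reagents that add atoms: none
Why: Fluoride-mediated cleavage of a silyl ether, to which the benzyl ethers and the oxolane are inert; the phenols are still protected at this point, so no phenoxide that could open the benzylic ether is exposed to the basic reagent.

Step 10
Reactants: 19 [(2S,3S,4S,5S)-2,5-bis(4-benzyloxy-3-methoxyphenyl)oxolane-3,4-diyl]dimethanol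
Product: 20 eduesmine, [(2S,3S,4S,5S)-2,5-bis(4-hydroxy-3-methoxyphenyl)oxolane-3,4-diyl]dimethanol
Conditions: H2 (1 atm), Pd/C (10 wt%), EtOAc–MeOH, rt
Reagents that add atoms: none
Why: Catalytic hydrogenolysis of aryl benzyl ethers, which under neutral conditions should be much faster than hydrogenolysis of the benzylic C–O bonds of the 2,5-diaryloxolane; no stereocentre is touched.

Compound list
1 | buta-1,3-diene | C=CC=C | starting material
2 | bis(pinacolato)diboron | CC1(C)OB(OC1(C)C)B1OC(C)(C)C(C)(C)O1 | starting material
3 | (Z)-1,4-bis(4,4,5,5-tetramethyl-1,3,2-dioxaborolan-2-yl)but-2-ene | CC1(C)OB(C/C=C\CB2OC(C)(C)C(C)(C)O2)OC1(C)C | intermediate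
4 | 4-benzyloxy-3-methoxybenzaldehyde (O-benzylvanillin) | COc1cc(C=O)ccc1OCc1ccccc1 | starting material
5 | syn adduct, pinacol borate ester of (1S,2R)-1-(4-benzyloxy-3-methoxyphenyl)-2-[(pinacolboryl)methyl]but-3-en-1-ol | CC1(C)OB(O[C@H](c2ccc(OCc3ccccc3)c(OC)c2)[C@H](CB2OC(C)(C)C(C)(C)O2)C=C)OC1(C)C | intermediate
6 | (1S,2S)-1-(4-benzyloxy-3-methoxyphenyl)-2-ethenylpropane-1,3-diol (syn) | O[C@H](c1ccc(OCc2ccccc2)c(OC)c1)[C@H](CO)C=C | intermediate
7 | (1S,2S)-1-(4-benzyloxy-3-methoxyphenyl)-2-{[(triisopropylsilyl)oxy]methyl}but-3-en-1-ol (syn) | O[C@H](c1ccc(OCc2ccccc2)c(OC)c1)[C@H](CO[Si](C(C)C)(C(C)C)C(C)C)C=C | intermediate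
8 | allyl bromide (3-bromoprop-1-ene) | C=CCBr | starting material
9 | (1S,2S)-1-(allyloxy)-1-(4-benzyloxy-3-methoxyphenyl)-2-{[(triisopropylsilyl)oxy]methyl}but-3-ene | C=CCO[C@H](c1ccc(OCc2ccccc2)c(OC)c1)[C@H](CO[Si](C(C)C)(C(C)C)C(C)C)C=C | intermediate
10 | (2S,3S)-2-(4-benzyloxy-3-methoxyphenyl)-3-{[(triisopropylsilyl)oxy]methyl}-3,6-dihydro-2H-pyran (2,3-cis) | O1[C@H](c2ccc(OCc3ccccc3)c(OC)c2)[C@H](CO[Si](C(C)C)(C(C)C)C(C)C)C=CC1 | intermediate
11 | p-toluenesulfonyl hydrazide | Cc1ccc(S(=O)(=O)NN)cc1 | starting material
12 | (E)-N′-(4-benzyloxy-3-methoxybenzylidene)-4-methylbenzenesulfonohydrazide | COc1cc(/C=N/NS(=O)(=O)c2ccc(C)cc2)ccc1OCc1ccccc1 | intermediate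
13 | sodium salt of 12 | COc1cc(/C=N/[N-]S(=O)(=O)c2ccc(C)cc2)ccc1OCc1ccccc1.[Na+] | intermediate
14 | (4-benzyloxy-3-methoxyphenyl)diazomethane | COc1cc(C=[N+]=[N-])ccc1OCc1ccccc1 | intermediate
15 | oxonium ylide: 10 carrying the (4-benzyloxy-3-methoxyphenyl)methanide group on its ring oxygen | [O+]1([CH-]c2ccc(OCc3ccccc3)c(OC)c2)[C@H](c2ccc(OCc3ccccc3)c(OC)c2)[C@H](CO[Si](C(C)C)(C(C)C)C(C)C)C=CC1 | intermediate
16 | (2S,3R,4S,5S)-2,5-bis(4-benzyloxy-3-methoxyphenyl)-3-ethenyl-4-{[(triisopropylsilyl)oxy]methyl}oxolane (2,3-cis, 3,4-trans, 4,5-cis) | COc1cc([C@H]2O[C@H](c3ccc(OCc4ccccc4)c(OC)c3)[C@H](CO[Si](C(C)C)(C(C)C)C(C)C)[C@H]2C=C)ccc1OCc1ccccc1 | intermediate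
17 | ozonide of 16 (3-(1,2,4-trioxolan-3-yl) in place of the vinyl group, trioxolane carbon unassigned) | COc1cc([C@H]2O[C@H](c3ccc(OCc4ccccc4)c(OC)c3)[C@H](CO[Si](C(C)C)(C(C)C)C(C)C)[C@H]2C5OCOO5)ccc1OCc1ccccc1 | intermediate
18 | [(2S,3S,4S,5S)-2,5-bis(4-benzyloxy-3-methoxyphenyl)-4-{[(triisopropylsilyl)oxy]methyl}oxolan-3-yl]methanol | COc1cc([C@H]2O[C@H](c3ccc(OCc4ccccc4)c(OC)c3)[C@H](CO[Si](C(C)C)(C(C)C)C(C)C)[C@H]2CO)ccc1OCc1ccccc1 | intermediate
19 | [(2S,3S,4S,5S)-2,5-bis(4-benzyloxy-3-methoxyphenyl)oxolane-3,4-diyl]dimethanol | COc1cc([C@H]2O[C@H](c3ccc(OCc4ccccc4)c(OC)c3)[C@H](CO)[C@H]2CO)ccc1OCc1ccccc1 | intermediate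
20 | eduesmine, [(2S,3S,4S,5S)-2,5-bis(4-hydroxy-3-methoxyphenyl)oxolane-3,4-diyl]dimethanol (2,3-cis, 3,4-trans, 4,5-cis) | COc1cc([C@H]2O[C@H](c3ccc(O)c(OC)c3)[C@H](CO)[C@H]2CO)ccc1O | target

Total step count: 10.
Longest linear sequence: 9 steps (steps 1 to 5 and 7 to 10, from butadiene); step 6 is a one-step branch from 4.

Steps most likely to fail

Step 7. The donor carbene may be too weakly electrophilic for an ether oxygen. It can then be consumed by coupling with the diazo compound, by cyclopropanation of the ring alkene or of the product vinyl group, or by a [1,2] shift. The ylide carbon may also be delivered to the wrong ring face.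

Step 2. Facial or syn/anti control may be incomplete in the Brønsted acid-catalysed allylboration, or addition to the electron-rich aldehyde may be slow enough for the uncatalysed pathway to compete. The fallback is a Lewis base-catalysed allylation with a (Z)-allyltrichlorosilane; it sets out from 4, uses commercial (Z)-but-2-ene-1,4-diol for the four-carbon unit, and comes back at 7, so step 3 is no longer needed. The diol is monosilylated (NaH, TIPSCl, THF) to the mono-TIPS ether F1 and converted with PPh3/CCl4 into the allylic chloride F2. HSiCl3, Et3N and CuCl (cat.) in Et2O turn this into the (Z)-allyltrichlorosilane F3 with retention of the alkene geometry. Addition to 4 is catalysed by a chiral 2,2′-bipyrrolidine-derived bisphosphoramide (enantiomer chosen for Si-face addition) with iPr2NEt in CH2Cl2 at −78 °C. It passes through a closed chair transition state at hypervalent silicon, so (Z) again translates into syn, and gives the trichlorosilyl ether F4, which aqueous NaHCO3 hydrolyses to 7.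

Step 8. Ozone may over-oxidise the two alkoxy arenes or the benzylic ether positions before the vinyl group is fully consumed, and the cis aldehyde stage may epimerise at C3. The fallback is a stepwise cleavage without ozone; it sets out from 16 and comes back at 18. OsO4 (cat.) with N-methylmorpholine N-oxide in acetone–water dihydroxylates the vinyl group to the 1,2-diol F5. NaIO4 in THF–water cleaves it to the aldehyde F6, which is reduced at once with NaBH4 in MeOH at −78 °C to 18.

Further compounds
F1 | step 2 | (Z)-4-[(triisopropylsilyl)oxy]but-2-en-1-ol | OC/C=C\CO[Si](C(C)C)(C(C)C)C(C)C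
F2 | step 2 | (Z)-(4-chlorobut-2-enyloxy)triisopropylsilane | ClC/C=C\CO[Si](C(C)C)(C(C)C)C(C)C
F3 | step 2 | (Z)-trichloro{4-[(triisopropylsilyl)oxy]but-2-enyl}silane | Cl[Si](Cl)(Cl)C/C=C\CO[Si](C(C)C)(C(C)C)C(C)C
F4 | step 2 | trichlorosilyl ether of 7 | Cl[Si](Cl)(Cl)O[C@H](c1ccc(OCc2ccccc2)c(OC)c1)[C@H](CO[Si](C(C)C)(C(C)C)C(C)C)C=C
F5 | step 8 | 1,2-diol from 16 (3-(1,2-dihydroxyethyl) in place of the vinyl group, carbinol carbon unassigned) | COc1cc([C@H]2O[C@H](c3ccc(OCc4ccccc4)c(OC)c3)[C@H](CO[Si](C(C)C)(C(C)C)C(C)C)[C@H]2C(O)CO)ccc1OCc1ccccc1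
F6 | step 8 | 2,5-bis(4-benzyloxy-3-methoxyphenyl)-4-{[(triisopropylsilyl)oxy]methyl}oxolane-3-carbaldehyde (2,3-cis, 3,4-trans, 4,5-cis) | COc1cc([C@H]2O[C@H](c3ccc(OCc4ccccc4)c(OC)c3)[C@H](CO[Si](C(C)C)(C(C)C)C(C)C)[C@H]2C=O)ccc1OCc1ccccc1
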